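**Plan**

Labels: ring A and ring P are the benzene and pyran rings of the acetylchromene (unprimed chromene numbers), ring B and ring Q those of the dimethoxychromene (primed numbers); C1'' is the methine carbon, which is S in the target.
Cuts: first the C5–O protecting group; then the C1''–H bond together with the C3=C4 alkene, traced back by allylic transposition to a C4 carbinol with an exocyclic C3=C1'' alkene; then, in one operation, the C1''–C6' and C3–C4 bonds.
Enabling feature: C4, C3 and C1'' form an allylic three-carbon unit on ring P, so C4 can be an aldehyde carbon on ring A, C3 and C1'' (with its methyl) the two carbons of a methyl alkyne hung on the O1–C2 ether, and the aryl group on C1'' a C6' boron reagent of ring B.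
Forward order: ring Q is closed first on the ring B phenol; the ring A alkynyl aldehyde, already carrying the C6 acetyl group, is built in six steps; ring P closes in the rhodium step that also joins the halves; transposition and deprotection finish.
Stereochemistry: the chiral diene on rhodium sets C4 (S), syn carbometalation sets the E alkene (ring B cis to C4), and hydride delivery anti to the C4 oxygen in the palladium step converts these two elements into the S methine centre.

Key step: step 9

The enantiomer of the diene ligand that leads to the 4S carbinol is assigned by a test reaction.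

**Route**

Step 1
Reactants: 1 2,4,6-trimethoxybenzaldehyde
Product: 2 2,6-dihydroxy-4-methoxybenzaldehyde
Conditions: AlCl3 (4 equiv), CH2Cl2, 0 °C → reflux; 1 M aq. HCl, 0 °C
Reagents that add atoms: none
Why: Chelation-controlled Lewis-acid O-demethylation: AlCl3 bridges the carbonyl oxygen and each ortho methoxy oxygen, so chloride should cleave only the two ortho O–CH3 bonds (as in the known conversion of 2,6-dimethoxybenzaldehyde into 2,6-dihydroxybenzaldehyde) and leave the para methoxy group.

Step 2
Reactants: 2 2,6-dihydroxy-4-methoxybenzaldehyde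
Product: 3 2-hydroxy-4-methoxy-6-(methoxymethoxy)benzaldehyde
Conditions: MOMCl (1.05 equiv), i-Pr2NEt, CH2Cl2, 0 °C
Reagents that add atoms: chloromethyl methyl ether, COCCl
Why: Williamson-type O-alkylation: the two hydroxyls are equivalent, and after the first alkylation the remaining one is held in the hydrogen bond to the aldehyde and is less nucleophilic, so one equivalent of reagent should stop at the mono-ether.

Step 3
Reactants: 3 2-hydroxy-4-methoxy-6-(methoxymethoxy)benzaldehyde; 4 3-chloro-3-methylbut-1-yne
Product: 5 4-methoxy-2-(methoxymethoxy)-6-[(2-methylbut-3-yn-2-yl)oxy]benzaldehyde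
Conditions: CuCl2·2H2O (1 mol %), DBU, MeCN, 0 °C → rt
Reagents that add atoms: none
Why: Copper-catalysed propargylic etherification: DBU deprotonates the chelated phenol, and the copper acetylide formed from the tertiary propargylic chloride ionises and is captured at the phenoxide oxygen, a reaction known to tolerate electron-poor and ortho-carbonyl phenols.

Step 4
Reactants: 5 4-methoxy-2-(methoxymethoxy)-6-[(2-methylbut-3-yn-2-yl)oxy]benzaldehyde
Product: 6 2-(dimethoxymethyl)-5-methoxy-1-(methoxymethoxy)-3-[(2-methylbut-3-yn-2-yl)oxy]benzene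
Conditions: HC(OMe)3, MeOH, PPTS (cat.), rt; Et3N quench
Reagents that add atoms: trimethyl orthoformate, COC(OC)OC; methanol, CO
Why: Acid-catalysed acetalisation with the orthoformate as water scavenger: the donor-stabilised oxocarbenium ion forms under PPTS catalysis, which is too weak to cleave the aryl MOM ether or the tertiary propargylic ether at room temperature, and the acetal masks the aldehyde for the two organolithium steps.

Step 5
Reactants: 6 2-(dimethoxymethyl)-5-methoxy-1-(methoxymethoxy)-3-[(2-methylbut-3-yn-2-yl)oxy]benzene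
Product: 8 2-(dimethoxymethyl)-5-methoxy-1-(methoxymethoxy)-3-[(2-methylpent-3-yn-2-yl)oxy]benzene, via lithium acetylide 7 (not isolated)
Conditions: n-BuLi (1.05 equiv), THF, −78 °C; MeI, −78 °C → rt
Reagents that add atoms: iodomethane, CI
Why: Deprotonation of the terminal alkyne (by far the most acidic C–H, ring lithiation being slow at −78 °C with one equivalent of base) followed by SN2 methylation of the lithium acetylide.

Step 6
Reactants: 8 2-(dimethoxymethyl)-5-methoxy-1-(methoxymethoxy)-3-[(2-methylpent-3-yn-2-yl)oxy]benzene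
Product: 12 3-acetyl-4-methoxy-2-(methoxymethoxy)-6-[(2-methylpent-3-yn-2-yl)oxy]benzaldehyde, via aryllithium 9 (not isolated), via lithium hemiaminal adduct 10 (not isolated), via keto acetal 11 (not isolated)
Conditions: n-BuLi (1.2 equiv), THF, −20 °C; MeC(O)N(OMe)Me, −78 → 0 °C; 1 M aq. HCl, THF, 0 °C
Reagents that add atoms: N-methoxy-N-methylacetamide, CC(=O)N(C)OC; water, O
Why: Directed ortho-metalation followed by Weinreb ketone synthesis: the ring C–H flanked by OMOM and OMe is the cooperative site (the other free position lies between OMe and a bulky tertiary alkoxy group), the chelated tetrahedral adduct prevents over-addition, and cold dilute acid collapses the adduct and hydrolyses the very labile electron-rich dimethyl acetal faster than the MOM ether.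

Step 7
Reactants: 13 4-bromo-3,5-dimethoxyphenol; 14 3-methylbut-2-enal
Product: 16 6-bromo-5,7-dimethoxy-2,2-dimethyl-2H-chromene, via ortho-quinone methide 15 (not isolated)
Conditions: ethylenediammonium diacetate (10 mol %), xylene, 140 °C
Reagents that add atoms: none
Why: Amine-salt-catalysed phenol–enal chromenylation (Knoevenagel-type condensation at the carbon ortho to the hydroxyl, then oxa-6π electrocyclisation of the ortho-quinone methide closes ring Q); the two ortho positions are equivalent, so only one chromene can form.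

Step 8
Reactants: 16 6-bromo-5,7-dimethoxy-2,2-dimethyl-2H-chromene
Product: 19 (5,7-dimethoxy-2,2-dimethyl-2H-chromen-6-yl)boronic acid, via chromenyllithium 17 (not isolated), via lithium triisopropoxyborate 18 (not isolated)
Conditions: n-BuLi (1.05 equiv), THF, −78 °C; B(Oi-Pr)3, −78 → 0 °C; dilute aq. HCl to pH 5–6, 0 °C
Reagents that add atoms: triisopropyl borate, CC(C)OB(OC(C)C)OC(C)C; water, O
Why: Bromine–lithium exchange at −78 °C (faster than any deprotonation) fixes the metal at C6', borate trapping and hydrolysis give the boronic acid, and the work-up is kept cold and near neutral because 2,6-dialkoxyarylboronic acids protodeboronate easily.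

Step 9
Reactants: 12 3-acetyl-4-methoxy-2-(methoxymethoxy)-6-[(2-methylpent-3-yn-2-yl)oxy]benzaldehyde; 19 (5,7-dimethoxy-2,2-dimethyl-2H-chromen-6-yl)boronic acid
Product: 20 1-[(3E,4S)-3-[1-(5,7-dimethoxy-2,2-dimethyl-2H-chromen-6-yl)ethylidene]-4-hydroxy-7-methoxy-5-(methoxymethoxy)-2,2-dimethyl-3,4-dihydro-2H-chromen-6-yl]ethan-1-one
Conditions: 19 (3 equiv), [RhCl(C2H4)2]2 (2.5 mol %), Bn-bod* [2,5-dibenzylbicyclo[2.2.2]octa-2,5-diene] (5.5 mol %, the enantiomer that delivers the 4S carbinol), KOH (0.3 equiv), 1,4-dioxane/H2O (10:1), 50 °C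
Reagents that add atoms: none
Why: The hydroxorhodium–diene complex (monovalent rhodium) takes the ring B aryl group from 19 by transmetalation, the arylrhodium species adds syn across the alkyne with the aryl group on the methyl-bearing carbon C1'' and rhodium on C3, the alkenylrhodium adds to the aldehyde carbon C4, and water protonates the rhodium alkoxide and returns the hydroxo complex. The closest known reaction type is the rhodium/chiral diene-catalysed asymmetric arylative cyclisation of alkynals with arylboronic acids, which gives cyclic allylic alcohols with a tetrasubstituted exocyclic alkene. Ring P closes in 6-exo-trig mode (C3 onto the exocyclic C=O at C4). The C4 configuration is set by the chiral diene, which selects the aldehyde face in the intramolecular carbonyl insertion, and the E alkene geometry follows from syn carbometalation with retention at the alkenyl–rhodium bond. The step needs regioselective insertion, secured by the quaternary C2 next to the alkyne (the bulky aryl group goes to the methyl terminus) and by the fact that only the C3-rhodium isomer can reach the aldehyde through a six-membered transition state; it also needs the alkenylrhodium to cyclise and not to migrate, which the two ortho methoxy groups of ring B secure by leaving no ortho C–H for a 1,4-rhodium shift. Direct arylation of the doubly ortho-substituted aldehyde and of the hindered acetyl group should be slow, and the excess of 19 compensates for protodeboronation of the 2,6-dialkoxyarylboronic acid.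

Step 10
Reactants: 20 1-[(3E,4S)-3-[1-(5,7-dimethoxy-2,2-dimethyl-2H-chromen-6-yl)ethylidene]-4-hydroxy-7-methoxy-5-(methoxymethoxy)-2,2-dimethyl-3,4-dihydro-2H-chromen-6-yl]ethan-1-one
Product: 21 (3E,4S)-6-acetyl-3-[1-(5,7-dimethoxy-2,2-dimethyl-2H-chromen-6-yl)ethylidene]-7-methoxy-5-(methoxymethoxy)-2,2-dimethyl-3,4-dihydro-2H-chromen-4-yl formate
Conditions: AcOCHO (preformed), pyridine, DMAP (cat.), CH2Cl2, −20 → 0 °C; neutral work-up, used without chromatography on acidic silica
Reagents that add atoms: acetic formic anhydride, CC(=O)OC=O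
Why: O-Formylation by acyl transfer with retention at C4: formyl is the smallest acyl group for the hindered carbinol, the formate is a poor enough leaving group not to ionise at the electron-rich benzylic position under basic conditions, and it carries the hydride needed in the next step.

Step 11
Reactants: 21 (3E,4S)-6-acetyl-3-[1-(5,7-dimethoxy-2,2-dimethyl-2H-chromen-6-yl)ethylidene]-7-methoxy-5-(methoxymethoxy)-2,2-dimethyl-3,4-dihydro-2H-chromen-4-yl formate
Product: 22 1-[3-[(1S)-1-(5,7-dimethoxy-2,2-dimethyl-2H-chromen-6-yl)ethyl]-7-methoxy-5-(methoxymethoxy)-2,2-dimethyl-2H-chromen-6-yl]ethan-1-one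
Conditions: Pd(OAc)2 (5 mol %), n-Bu3P (5 mol %), THF, 25–40 °C
Reagents that add atoms: none
Why: Palladium-catalysed hydrogenolysis of an allylic formate with 1,3-transposition (Tsuji–Trost-type ionisation, then decarboxylative hydride transfer): zerovalent palladium ionises the pseudo-axial C4–O bond with inversion, loss of CO2 from the palladium formate held at the secondary C4 terminus gives a hydride that is passed to the tertiary C1'' terminus on the palladium face, so the E geometry and the 4S centre should translate into the S methine centre while the C3=C4 alkene of ring P forms.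

Step 12
Reactants: 22 1-[3-[(1S)-1-(5,7-dimethoxy-2,2-dimethyl-2H-chromen-6-yl)ethyl]-7-methoxy-5-(methoxymethoxy)-2,2-dimethyl-2H-chromen-6-yl]ethan-1-one
Product: 23 1-[3-[(1S)-1-(5,7-dimethoxy-2,2-dimethyl-2H-chromen-6-yl)ethyl]-5-hydroxy-7-methoxy-2,2-dimethyl-2H-chromen-6-yl]ethan-1-one (CNP0303487.1)
Conditions: HCl (0.5 M) in MeOH, rt
Reagents that add atoms: none
Why: Acid-catalysed acetal exchange (MOM cleavage), eased by the hydrogen bond from the freed phenol to the acetyl group, under conditions dilute enough to leave the aryl methyl ethers, both 2,2-dimethylchromene units and the methine stereocentre untouched.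

**Compound list**

1 | 2,4,6-trimethoxybenzaldehyde | COc1cc(OC)c(C=O)c(OC)c1 | starting material
2 | 2,6-dihydroxy-4-methoxybenzaldehyde | COc1cc(O)c(C=O)c(O)c1 | intermediate
3 | 2-hydroxy-4-methoxy-6-(methoxymethoxy)benzaldehyde | COCOc1cc(OC)cc(O)c1C=O | intermediate
4 | 3-chloro-3-methylbut-1-yne | CC(C)(Cl)C#C | starting material
5 | 4-methoxy-2-(methoxymethoxy)-6-[(2-methylbut-3-yn-2-yl)oxy]benzaldehyde | COCOc1cc(OC)cc(OC(C)(C)C#C)c1C=O | intermediate
6 | 2-(dimethoxymethyl)-5-methoxy-1-(methoxymethoxy)-3-[(2-methylbut-3-yn-2-yl)oxy]benzene | COCOc1cc(OC)cc(OC(C)(C)C#C)c1C(OC)OC | intermediate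
7 | lithium acetylide of 6 (not isolated) | COCOc1cc(OC)cc(OC(C)(C)C#C[Li])c1C(OC)OC | intermediate
8 | 2-(dimethoxymethyl)-5-methoxy-1-(methoxymethoxy)-3-[(2-methylpent-3-yn-2-yl)oxy]benzene | COCOc1cc(OC)cc(OC(C)(C)C#CC)c1C(OC)OC | intermediate
9 | [3-(dimethoxymethyl)-6-methoxy-2-(methoxymethoxy)-4-[(2-methylpent-3-yn-2-yl)oxy]phenyl]lithium (not isolated) | COCOc1c([Li])c(OC)cc(OC(C)(C)C#CC)c1C(OC)OC | intermediate
10 | lithium 1-[3-(dimethoxymethyl)-6-methoxy-2-(methoxymethoxy)-4-[(2-methylpent-3-yn-2-yl)oxy]phenyl]-1-[methoxy(methyl)amino]ethan-1-olate (not isolated) | COCOc1c(C(C)(O[Li])N(C)OC)c(OC)cc(OC(C)(C)C#CC)c1C(OC)OC | intermediate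
11 | 1-[3-(dimethoxymethyl)-6-methoxy-2-(methoxymethoxy)-4-[(2-methylpent-3-yn-2-yl)oxy]phenyl]ethan-1-one (not isolated) | COCOc1c(C(C)=O)c(OC)cc(OC(C)(C)C#CC)c1C(OC)OC | intermediate
12 | 3-acetyl-4-methoxy-2-(methoxymethoxy)-6-[(2-methylpent-3-yn-2-yl)oxy]benzaldehyde | COCOc1c(C(C)=O)c(OC)cc(OC(C)(C)C#CC)c1C=O | intermediate
13 | 4-bromo-3,5-dimethoxyphenol | COc1cc(O)cc(OC)c1Br | starting material
14 | 3-methylbut-2-enal | CC(C)=CC=O | starting material
15 | 4-bromo-3,5-dimethoxy-6-(3-methylbut-2-en-1-ylidene)cyclohexa-2,4-dien-1-one (ortho-quinone methide, not isolated) | O=C1C=C(OC)C(Br)=C(OC)C1=CC=C(C)C | intermediate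
16 | 6-bromo-5,7-dimethoxy-2,2-dimethyl-2H-chromene | COc1cc2c(c(OC)c1Br)C=CC(C)(C)O2 | intermediate
17 | (5,7-dimethoxy-2,2-dimethyl-2H-chromen-6-yl)lithium (not isolated) | COc1cc2c(c(OC)c1[Li])C=CC(C)(C)O2 | intermediate
18 | lithium (5,7-dimethoxy-2,2-dimethyl-2H-chromen-6-yl)tri(propan-2-yloxy)borate (not isolated) | COc1cc2c(c(OC)c1[B-](OC(C)C)(OC(C)C)OC(C)C)C=CC(C)(C)O2.[Li+] | intermediate
19 | (5,7-dimethoxy-2,2-dimethyl-2H-chromen-6-yl)boronic acid | COc1cc2c(c(OC)c1B(O)O)C=CC(C)(C)O2 | intermediate
20 | 1-[(3E,4S)-3-[1-(5,7-dimethoxy-2,2-dimethyl-2H-chromen-6-yl)ethylidene]-4-hydroxy-7-methoxy-5-(methoxymethoxy)-2,2-dimethyl-3,4-dihydro-2H-chromen-6-yl]ethan-1-one | COc1cc2c(c(OCOC)c1C(C)=O)[C@@H](O)/C(=C(/C)c1c(OC)cc3c(c1OC)C=CC(C)(C)O3)C(C)(C)O2 | intermediate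
21 | (3E,4S)-6-acetyl-3-[1-(5,7-dimethoxy-2,2-dimethyl-2H-chromen-6-yl)ethylidene]-7-methoxy-5-(methoxymethoxy)-2,2-dimethyl-3,4-dihydro-2H-chromen-4-yl formate | COc1cc2c(c(OCOC)c1C(C)=O)[C@@H](OC=O)/C(=C(/C)c1c(OC)cc3c(c1OC)C=CC(C)(C)O3)C(C)(C)O2 | intermediate
22 | 1-[3-[(1S)-1-(5,7-dimethoxy-2,2-dimethyl-2H-chromen-6-yl)ethyl]-7-methoxy-5-(methoxymethoxy)-2,2-dimethyl-2H-chromen-6-yl]ethan-1-one | COc1cc2c(c(OCOC)c1C(C)=O)C=C([C@H](C)c1c(OC)cc3c(c1OC)C=CC(C)(C)O3)C(C)(C)O2 | intermediate
23 | 1-[3-[(1S)-1-(5,7-dimethoxy-2,2-dimethyl-2H-chromen-6-yl)ethyl]-5-hydroxy-7-methoxy-2,2-dimethyl-2H-chromen-6-yl]ethan-1-one | COc1cc2c(c(O)c1C(C)=O)C=C([C@H](C)c1c(OC)cc3c(c1OC)C=CC(C)(C)O3)C(C)(C)O2 | target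

**Step count and risks**

Total step count: 12. Longest linear sequence: 10 steps (steps 1–6, then 9–12); steps 7–8 form the ring B branch.

Most likely to fail, riskiest first:

Step 9. Transmetalation of the doubly ortho-substituted aryl group from boron to rhodium may be slower than base-mediated protodeboronation of 19, so the aryl donor is consumed before the alkyne is carbometalated; facial selectivity at the hindered aldehyde may also be lower than with simple alkynals. The fallback changes the aryl donor class and works without water or base. It sets out from bromide 16 and aldehyde 12. Bromine–lithium exchange as in step 8 gives 17, which ZnCl2 converts into the arylzinc chloride F1. Arylzinc chlorides transmetalate rapidly to chlororhodium–diene complexes in THF (the known rhodium/chiral diene-catalysed additions of arylzinc chlorides), so the same syn insertion and carbonyl addition should run with [RhCl(C2H4)2]2 and Bn-bod* of the required handedness at 0–25 °C and leave the chlorozinc alkoxide F2. Neutral aqueous work-up converts F2 into 20, where the route is rejoined.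

Step 11. Hydride may be delivered to C4 instead of C1'' (leaving the ethylidene chroman), the allylpalladium intermediate may lose a β-hydrogen from the C1'' methyl group to give a diene, and the stereochemical relay is eroded if the electron-rich benzylic formate ionises without palladium or if the allylpalladium species exchanges faces. The fallback replaces metal-mediated delivery by a concerted sigmatropic hydrogen transfer. It sets out from carbinol 20. A Mitsunobu reaction with 2-nitrobenzenesulfonylhydrazide (PPh3, DEAD, THF/N-methylmorpholine, −30 °C) should give, with inversion at C4, the N-allyl-N-sulfonylhydrazine F3. On warming to room temperature this loses 2-nitrobenzenesulfinic acid to give the allylic diazene F4, whose retro-ene loss of N2 passes hydrogen suprafacially to C1'' and moves the alkene to C3=C4. Hydrogen again enters anti to the original C4 oxygen, so the sequence comes back to the route at 22. Its own weak point is that the Mitsunobu intermediate may ionise at the electron-rich benzylic C4, which is why it is the fallback and not the main line.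

Step 6. The base may deprotonate the propargylic methyl group or the ring position between the methoxy and tert-alkoxy groups in competition with the OMOM/OMe-flanked position, and the hindered aryllithium may enolise the Weinreb amide instead of adding to it. The fallback introduces the acetyl group only after the alkyne has been consumed. It sets out from acetal 8. Cold dilute HCl hydrolyses 8 to the aldehyde F5, which is carried through the chemistry of steps 9, 10 and 11 to give in turn the carbinol F6, the formate F7 and the MOM-protected chromene F8. In F8 the only OMOM-flanked ring C–H is C6–H, so n-BuLi (THF, −20 °C) should give the aryllithium F9, which adds to N-methoxy-N-methylacetamide to give the lithium hemiaminal adduct F10. Aqueous work-up releases the ketone and the route is rejoined at 22.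

**Further compounds**

F1 | step 9 | chlorido(5,7-dimethoxy-2,2-dimethyl-2H-chromen-6-yl)zinc | COc1cc2c(c(OC)c1[Zn]Cl)C=CC(C)(C)O2
F2 | step 9 | chlorozinc (3E,4S)-6-acetyl-3-[1-(5,7-dimethoxy-2,2-dimethyl-2H-chromen-6-yl)ethylidene]-7-methoxy-5-(methoxymethoxy)-2,2-dimethyl-3,4-dihydro-2H-chromen-4-olate | COc1cc2c(c(OCOC)c1C(C)=O)[C@@H](O[Zn]Cl)/C(=C(/C)c1c(OC)cc3c(c1OC)C=CC(C)(C)O3)C(C)(C)O2
F3 | step 11 | N-[(3E,4R)-6-acetyl-3-[1-(5,7-dimethoxy-2,2-dimethyl-2H-chromen-6-yl)ethylidene]-7-methoxy-5-(methoxymethoxy)-2,2-dimethyl-3,4-dihydro-2H-chromen-4-yl]-2-nitrobenzenesulfonohydrazide | COc1cc2c(c(OCOC)c1C(C)=O)[C@H](N(N)S(=O)(=O)c1ccccc1[N+](=O)[O-])/C(=C(/C)c1c(OC)cc3c(c1OC)C=CC(C)(C)O3)C(C)(C)O2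
F4 | step 11 | 1-[(3E,4R)-4-diazenyl-3-[1-(5,7-dimethoxy-2,2-dimethyl-2H-chromen-6-yl)ethylidene]-7-methoxy-5-(methoxymethoxy)-2,2-dimethyl-3,4-dihydro-2H-chromen-6-yl]ethan-1-one | COc1cc2c(c(OCOC)c1C(C)=O)[C@H](N=N)/C(=C(/C)c1c(OC)cc3c(c1OC)C=CC(C)(C)O3)C(C)(C)O2
F5 | step 6 | 4-methoxy-2-(methoxymethoxy)-6-[(2-methylpent-3-yn-2-yl)oxy]benzaldehyde | COCOc1cc(OC)cc(OC(C)(C)C#CC)c1C=O
F6 | step 6 | (3E,4S)-3-[1-(5,7-dimethoxy-2,2-dimethyl-2H-chromen-6-yl)ethylidene]-7-methoxy-5-(methoxymethoxy)-2,2-dimethyl-3,4-dihydro-2H-chromen-4-ol | COc1cc2c(c(OCOC)c1)[C@@H](O)/C(=C(/C)c1c(OC)cc3c(c1OC)C=CC(C)(C)O3)C(C)(C)O2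
F7 | step 6 | (3E,4S)-3-[1-(5,7-dimethoxy-2,2-dimethyl-2H-chromen-6-yl)ethylidene]-7-methoxy-5-(methoxymethoxy)-2,2-dimethyl-3,4-dihydro-2H-chromen-4-yl formate | COc1cc2c(c(OCOC)c1)[C@@H](OC=O)/C(=C(/C)c1c(OC)cc3c(c1OC)C=CC(C)(C)O3)C(C)(C)O2
F8 | step 6 | 5,7-dimethoxy-6-[(1S)-1-[7-methoxy-5-(methoxymethoxy)-2,2-dimethyl-2H-chromen-3-yl]ethyl]-2,2-dimethyl-2H-chromene | COc1cc2c(c(OCOC)c1)C=C([C@H](C)c1c(OC)cc3c(c1OC)C=CC(C)(C)O3)C(C)(C)O2
F9 | step 6 | [3-[(1S)-1-(5,7-dimethoxy-2,2-dimethyl-2H-chromen-6-yl)ethyl]-7-methoxy-5-(methoxymethoxy)-2,2-dimethyl-2H-chromen-6-yl]lithium | COc1cc2c(c(OCOC)c1[Li])C=C([C@H](C)c1c(OC)cc3c(c1OC)C=CC(C)(C)O3)C(C)(C)O2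
F10 | step 6 | lithium 1-[3-[(1S)-1-(5,7-dimethoxy-2,2-dimethyl-2H-chromen-6-yl)ethyl]-7-methoxy-5-(methoxymethoxy)-2,2-dimethyl-2H-chromen-6-yl]-1-[methoxy(methyl)amino]ethan-1-olate | COc1cc2c(c(OCOC)c1C(C)(O[Li])N(C)OC)C=C([C@H](C)c1c(OC)cc3c(c1OC)C=CC(C)(C)O3)C(C)(C)O2
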